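**Plan**

1. Atoms carry the numbers of the target SMILES (C1 methyl to C26). Retrosynthesis: C1 is taken off (C2 methylene), the lactone is opened at O19–C17, ring D is cut at C13–C14, the C14=C15 alkylidene goes back to a C14 ketone, ring A is cut at C2–C3, rings B and C at N4–C26 and C23–C26, then C21–C22, C6–C21, C5–C6 and C8–C9.
2. Forward: ring E comes from cyclopentenone and is grown into a nitroalkene; a pyrroline template sets C21; rings B and C close together, then ring A, then ring D (palladium), then the lactone; the C1 methyl is added last.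
3. Stereochemistry: C9 from a CBS reduction relayed by a Claisen shift; C6 from a thiourea-catalysed Michael addition; C21 from attack anti to the C6 chain on a cyclic enamino ester; C26 and C23 from the bridged ring fusion; C14 from the tether; C2 from hydrogenation on the open face of ring A.
4. Two choices: C13 carries bromine from the first step, so no late regioselective enolisation is needed; the C1 methyl is held back because it lies on the concave face of ring A next to C5 and C22, so it is set under kinetic control in the last step.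

Key step: step 20

Assumption: the (1R,2R)-thiourea is taken to select the nitroalkene face as in its aryl-nitroalkene cases, which corresponds to (S)-C6 here; if the adduct proves antipodal, the (1S,2S)-catalyst is used.

**Route**

Step 1
Reactants: 1 cyclopent-2-en-1-one
Product: 3 2-bromocyclopent-2-en-1-one, via 2,3-dibromocyclopentan-1-one 2 (not isolated)
Conditions: Br2, CH2Cl2, 0 °C; then Et3N, 0 °C to rt
Reagents that add atoms: bromine, BrBr
Why: Bromine adds across the enone and triethylamine removes the acidic α-hydrogen with loss of the β-bromide (addition–elimination), leaving bromine on the α-carbon.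

Step 2
Reactants: 3 2-bromocyclopent-2-en-1-one
Product: 4 (1S)-2-bromocyclopent-2-en-1-ol
Conditions: (R)-2-methyl-CBS-oxazaborolidine (10 mol %), BH3·SMe2, THF, −20 °C; MeOH quench
Reagents that add atoms: none
Why: Corey–Bakshi–Shibata reduction, in which the bromoalkenyl arm acts as the large group so that the (R)-catalyst should give the (S)-alcohol, the source of C9.

Step 3
Reactants: 4 (1S)-2-bromocyclopent-2-en-1-ol
Product: 6 ethyl [(1S)-2-bromocyclopent-2-en-1-yl]acetate, via ketene acetal 5 (not isolated)
Conditions: MeC(OEt)3, EtCO2H (cat.), 140 °C, EtOH distilled off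
Reagents that add atoms: triethyl orthoacetate, CC(OCC)(OCC)OCC
Why: Johnson–Claisen rearrangement, whose suprafacial [3,3] shift relays the C–O configuration to the new C8–C9 bond and leaves bromine on the alkene carbon next to C9.

Step 4
Reactants: 6 ethyl [(1S)-2-bromocyclopent-2-en-1-yl]acetate
Product: 7 [(1S)-2-bromocyclopent-2-en-1-yl]acetaldehyde
Conditions: i-Bu2AlH, CH2Cl2, −78 °C; aq. potassium sodium tartrate
Reagents that add atoms: none
Why: Partial ester reduction by i-Bu2AlH stops at the aluminium hemiacetal at low temperature and gives the aldehyde on work-up.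

Step 5
Reactants: 7 [(1S)-2-bromocyclopent-2-en-1-yl]acetaldehyde
Product: 9 3-[(1S)-2-bromocyclopent-2-en-1-yl]propanal, via methyl enol ether 8 (not isolated)
Conditions: MeOCH2PPh3Cl, KOt-Bu, THF, 0 °C; then 2 M HCl, THF, rt
Reagents that add atoms: (methoxymethyl)triphenylphosphonium chloride, COC[P+](c1ccccc1)(c1ccccc1)c1ccccc1.[Cl-]; water, O
Why: Wittig methoxymethylenation followed by enol ether hydrolysis is the standard one-carbon homologation of an aldehyde and supplies C6.

Step 6
Reactants: 9 3-[(1S)-2-bromocyclopent-2-en-1-yl]propanal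
Product: 12 (5R)-1-bromo-5-[(3E)-4-nitrobut-3-en-1-yl]cyclopent-1-ene, via nitro alcohol 10 (not isolated), via nitro mesylate 11 (not isolated)
Conditions: MeNO2, Et3N (cat.), 0 °C to rt; evaporate; then MsCl, Et3N, CH2Cl2, 0 °C
Reagents that add atoms: nitromethane, C[N+](=O)[O-]
Why: Henry reaction followed by mesylation and E1cB elimination gives the (E)-nitroalkene and brings in C5 and N4.

Step 7
Reactants: 12 (5R)-1-bromo-5-[(3E)-4-nitrobut-3-en-1-yl]cyclopent-1-ene; 13 methyl 4,4-dimethoxy-3-oxobutanoate
Product: 14 methyl (3S)-5-[(1R)-2-bromocyclopent-2-en-1-yl]-2-(2,2-dimethoxyacetyl)-3-(nitromethyl)pentanoate (C21 epimers)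
Conditions: 1-[3,5-bis(trifluoromethyl)phenyl]-3-[(1R,2R)-2-(dimethylamino)cyclohexyl]thiourea (10 mol %), toluene, rt
Reagents that add atoms: none
Why: Organocatalytic Michael addition of a β-keto ester to a nitroalkene, in which the thiourea binds the nitro group while the amine delivers the enol to one face of C6 to give (S)-C6; C21 stays epimeric and becomes planar in step 8.

Step 8
Reactants: 14 nitro keto ester
Product: 16 methyl (4S)-4-{2-[(1R)-2-bromocyclopent-2-en-1-yl]ethyl}-2-(dimethoxymethyl)-4,5-dihydro-1H-pyrrole-3-carboxylate, via amino keto ester 15 (not isolated)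
Conditions: Zn dust, AcOH, 0 °C to rt
Reagents that add atoms: none
Why: Nitro reduction by zinc is followed at once by condensation of the amine with the γ-ketone (enamine formation), giving the conjugated five-membered enamino ester that holds C6 and C21 in one ring.

Step 9
Reactants: 16 cyclic enamino ester; 17 but-3-en-2-one
Product: 18 methyl (3S,4R)-3-{2-[(1R)-2-bromocyclopent-2-en-1-yl]ethyl}-5-(dimethoxymethyl)-4-(3-oxobutyl)-3,4-dihydro-2H-pyrrole-4-carboxylate
Conditions: toluene, 60 °C
Reagents that add atoms: none
Why: Aza-ene-type Michael addition of a secondary enamino ester to an enone, in which the enone reaches C21 on the ring face opposite the C6 chain and so sets the quaternary centre with the oxobutyl arm trans to that chain.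

Step 10
Reactants: 18 quaternary pyrroline
Product: 19 ring-opened N-Fmoc amino diketone acetal (C6 and C21 as in 18)
Conditions: FmocCl, NaHCO3, dioxane–H2O, 0 °C to rt
Reagents that add atoms: 9-fluorenylmethyl chloroformate, O=C(Cl)OCC1c2ccccc2-c2ccccc12; water, O
Why: Schotten–Baumann acylation of a cyclic ketimine gives an N-acyliminium ion that has no ring hydrogen to lose (C21 is quaternary), so water adds and the ring opens to the carbamate-protected amino ketone.

Step 11
Reactants: 19 N-Fmoc amino diketone acetal
Product: 20 N-Fmoc 2-azabicyclo[3.2.1]octan-8-one (rings B and C; C23 acetyl drawn endo)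
Conditions: CF3CO2H, CH2Cl2, 0 to 40 °C
Reagents that add atoms: none
Why: N-acyliminium Mannich cyclisation, in which the carbamate nitrogen condenses with acetal carbon C26 to a six-membered N-acyliminium ion (ring B) that the enol of the methyl ketone attacks through C23 in a 5-exo closure (ring C); the bridge dictates C26 and C23 stays free to equilibrate.

Step 12
Reactants: 20 N-Fmoc bicyclic ketone
Product: 21 bicyclic secondary amine
Conditions: piperidine, DMF, rt
Reagents that add atoms: none
Why: Base-induced E1cB cleavage of the fluorenylmethyl carbamate frees N4, the dibenzofulvene being trapped by piperidine.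

Step 13
Reactants: 21 bicyclic secondary amine
Product: 22 azatricyclic diketone ester (rings A to C; C14 and C24 ketones)
Conditions: (CH2O)n, AcOH, 70 °C
Reagents that add atoms: formaldehyde (as paraformaldehyde), C=O
Why: Intramolecular Mannich reaction, in which the N4 methyleneiminium ion is attacked by the methyl-side enol of the C24 ketone in a 6-endo closure that forms ring A; only the endo acetyl epimer can close, and acid supplies it by enolisation at C23.

Step 14
Reactants: 22 azatricyclic diketone ester; 23 ethane-1,2-diol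
Product: 24 C24 dioxolane of 22
Conditions: p-TsOH·H2O (1.2 equiv), benzene, reflux (Dean–Stark)
Reagents that add atoms: none
Why: Acid-catalysed ketalisation should take the ring A ketone only, because the C14 ketone sits between a quaternary and a bridgehead carbon and next to the protonated nitrogen, which disfavours an oxocarbenium ion there.

Step 15
Reactants: 24 keto ester ketal
Product: 25 diol (C20 hydroxymethyl; C14 carbinol of unassigned configuration)
Conditions: LiAlH4, THF, 0 °C
Reagents that add atoms: none
Why: Hydride reduction of the ester gives the C20 carbinol and also reduces the C14 ketone, which is of no consequence because step 17 restores it.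

Step 16
Reactants: 25 diol
Product: 26 C20 tert-butyldimethylsilyl ether
Conditions: TBSCl, imidazole, DMF, 0 °C to rt
Reagents that add atoms: tert-butyldimethylsilyl chloride, CC(C)(C)[Si](C)(C)Cl
Why: Silylation distinguishes the primary C20 hydroxyl from the hindered bridge carbinol at C14.

Step 17
Reactants: 26 silyl ether carbinol
Product: 27 C14 ketone
Conditions: Dess–Martin periodinane, NaHCO3, CH2Cl2, rt
Reagents that add atoms: none
Why: Dess–Martin oxidation returns the C14 ketone, which cannot enolise because C21 is quaternary and C26 is a bridgehead.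

Step 18
Reactants: 27 C14 ketone; 28 (2-carboxyethyl)triphenylphosphonium bromide
Product: 29 C14=C15 alkylidene propanoic acid
Conditions: NaN(SiMe3)2 (2 equiv per equiv of 28), THF, 0 °C; then 27, rt to 60 °C; aq. NaH2PO4
Reagents that add atoms: none
Why: Wittig olefination of a strained, non-enolisable bridge ketone with the carboxylate ylide gives the alkylidene with the acid chain expected on the C26 side, the smaller flank; either alkene isomer serves in step 20.

Step 19
Reactants: 29 alkylidene acid
Product: 30 methyl ester (cyclisation precursor)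
Conditions: Me3SiCHN2, MeOH–toluene, 0 °C
Reagents that add atoms: (trimethylsilyl)diazomethane, C[Si](C)(C)C=[N+]=[N-]
Why: Esterification with a diazoalkane needs no base, so the β,γ-alkene stays in place and the tertiary amine is not quaternised.

Step 20
Reactants: 30 alkenyl bromide alkylidene ester
Product: 31 pentacyclic E-enoate (ring D closed; C14 quaternary)
Conditions: Pd(OAc)2 (10 mol %), PPh3 (30 mol %), Ag2CO3 (2 equiv), MeCN, 80 °C
Reagents that add atoms: none
Why: Zerovalent palladium formed from Pd(OAc)2 and PPh3 inserts into the C13–Br bond, Ag2CO3 removes bromide to give a cationic alkenylpalladium species, syn carbopalladation of the C14=C15 alkylidene forms C13–C14, and syn β-hydride elimination from C16 releases the E-enoate. The closest known reaction type is the intramolecular Heck cyclisation of alkenyl halides and triflates onto trisubstituted alkenes to build quaternary carbons. Ring D (C6, C7, C8, C9, C13, C14, C21) closes in the 7-exo-trig mode. C14 is fixed by the tether, since C7 stands on C6 syn to the C14 bridge and C13 can therefore reach only the alkylidene face above N4–C5–C6. The step needs exo rather than 8-endo insertion and must be faster than drift of the β,γ-alkene into conjugation; the short tether favours the exo mode and the insoluble silver carbonate keeps soluble base out of the medium. The C12=C13 alkene stays where it is because C14 carries no hydrogen.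

Step 21
Reactants: 31 pentacyclic enoate
Product: 32 saturated methyl ester
Conditions: Mg turnings, MeOH, rt
Reagents that add atoms: none
Why: Dissolving-metal conjugate reduction with magnesium in methanol saturates only the enoate alkene, the isolated C12=C13 bond being inert to electron transfer.

Step 22
Reactants: 32 saturated ester
Product: 34 keto lactone lacking C1, via hydroxy keto ester 33 (not isolated)
Conditions: 2 M HCl, THF, 40 °C; evaporate; then p-TsOH·H2O, toluene, 4 Å sieves, 100 °C
Reagents that add atoms: water, O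
Why: Acid hydrolysis removes the silyl ether and the dioxolane, and acid-catalysed transesterification (lactonisation) then joins the C20 hydroxyl and the C17 ester, which C21 and C14 hold next to each other.

Step 23
Reactants: 34 keto lactone
Product: 35 C2-methylene ketone
Conditions: (CH2O)n, i-Pr2NH·CF3CO2H, THF, reflux
Reagents that add atoms: formaldehyde (as paraformaldehyde), C=O
Why: Mannich-type α-methylenation (aminomethylation then elimination) can occur only at C2, since C23 is a methine and the lactone does not enolise under these conditions.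

Step 24
Reactants: 35 C2-methylene ketone
Product: 36 target CNP0292775.1
Conditions: H2 (1 atm), RhCl(PPh3)3 (10 mol %), benzene–EtOH, rt
Reagents that add atoms: none
Why: Homogeneous hydrogenation reduces the 1,1-disubstituted enone alkene and spares the trisubstituted C12=C13 bond; hydrogen should arrive on the open face of ring A away from C5 and C22, which places the methyl on the cage side as in the target.

**Compound list**

1 | cyclopent-2-en-1-one | O=C1C=CCC1 | starting material
2 | trans-2,3-dibromocyclopentan-1-one (racemic) | O=C1CCC(Br)C1Br | intermediate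
3 | 2-bromocyclopent-2-en-1-one | O=C1CCC=C1Br | intermediate
4 | (1S)-2-bromocyclopent-2-en-1-ol | O[C@H]1CCC=C1Br | intermediate
5 | (5S)-1-bromo-5-[(1-ethoxyethenyl)oxy]cyclopent-1-ene | C=C(OCC)O[C@H]1CCC=C1Br | intermediate
6 | ethyl [(1S)-2-bromocyclopent-2-en-1-yl]acetate | CCOC(=O)C[C@@H]1CCC=C1Br | intermediate
7 | [(1S)-2-bromocyclopent-2-en-1-yl]acetaldehyde | O=CC[C@@H]1CCC=C1Br | intermediate
8 | (5S)-1-bromo-5-(3-methoxyprop-2-en-1-yl)cyclopent-1-ene (E/Z mixture) | COC=CC[C@@H]1CCC=C1Br | intermediate
9 | 3-[(1S)-2-bromocyclopent-2-en-1-yl]propanal | O=CCC[C@@H]1CCC=C1Br | intermediate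
10 | 4-[(1S)-2-bromocyclopent-2-en-1-yl]-1-nitrobutan-2-ol (carbinol epimers) | OC(C[N+](=O)[O-])CC[C@@H]1CCC=C1Br | intermediate
11 | 4-[(1S)-2-bromocyclopent-2-en-1-yl]-1-nitrobutan-2-yl methanesulfonate | CS(=O)(=O)OC(C[N+](=O)[O-])CC[C@@H]1CCC=C1Br | intermediate
12 | (5R)-1-bromo-5-[(3E)-4-nitrobut-3-en-1-yl]cyclopent-1-ene | [O-][N+](=O)/C=C/CC[C@@H]1CCC=C1Br | intermediate
13 | methyl 4,4-dimethoxy-3-oxobutanoate | COC(=O)CC(=O)C(OC)OC | starting material
14 | methyl (3S)-5-[(1R)-2-bromocyclopent-2-en-1-yl]-2-(2,2-dimethoxyacetyl)-3-(nitromethyl)pentanoate (C21 epimers) | COC(=O)C(C(=O)C(OC)OC)[C@@H](C[N+](=O)[O-])CC[C@@H]1CCC=C1Br | intermediate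
15 | methyl (3S)-3-(aminomethyl)-5-[(1R)-2-bromocyclopent-2-en-1-yl]-2-(2,2-dimethoxyacetyl)pentanoate | COC(=O)C(C(=O)C(OC)OC)[C@@H](CN)CC[C@@H]1CCC=C1Br | intermediate
16 | methyl (4S)-4-{2-[(1R)-2-bromocyclopent-2-en-1-yl]ethyl}-2-(dimethoxymethyl)-4,5-dihydro-1H-pyrrole-3-carboxylate | COC(=O)C1=C(C(OC)OC)NC[C@H]1CC[C@@H]2CCC=C2Br | intermediate
17 | but-3-en-2-one | CC(=O)C=C | starting material
18 | methyl (3S,4R)-3-{2-[(1R)-2-bromocyclopent-2-en-1-yl]ethyl}-5-(dimethoxymethyl)-4-(3-oxobutyl)-3,4-dihydro-2H-pyrrole-4-carboxylate | COC(=O)[C@@]1(CCC(C)=O)C(C(OC)OC)=NC[C@H]1CC[C@@H]2CCC=C2Br | intermediate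
19 | N-Fmoc amino diketone acetal: C21 bears CO2Me, 3-oxobutyl, dimethoxyacetyl and the C6 carbon; C6 bears CH2NHFmoc and the bromocyclopentenylethyl chain | COC(=O)[C@@](CCC(C)=O)(C(=O)C(OC)OC)[C@@H](CNC(=O)OCC1c2ccccc2-c2ccccc12)CC[C@@H]1CCC=C1Br | intermediate
20 | N-Fmoc 2-azabicyclo[3.2.1]octan-8-one: CO2Me on bridgehead C21, C6 chain syn to the C14 bridge, acetyl endo on C23 (exo epimer equilibrates) | O=C(OCC1c2ccccc2-c2ccccc12)N1C[C@@H](CC[C@@H]2CCC=C2Br)[C@]3(C(=O)OC)C[C@H](C(C)=O)[C@H]1C3=O | intermediate
21 | free secondary amine of 20 | N1C[C@@H](CC[C@@H]2CCC=C2Br)[C@]3(C(=O)OC)C[C@H](C(C)=O)[C@H]1C3=O | intermediate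
22 | azatricyclic diketone ester (rings A, B, C; ketones at C14 and C24; C20 methyl ester) | C1CN2C[C@@H](CC[C@@H]3CCC=C3Br)[C@]4(C(=O)OC)C[C@H](C1=O)[C@H]2C4=O | intermediate
23 | ethane-1,2-diol | OCCO | starting material
24 | C24 1,3-dioxolane of 22 | C1CN2C[C@@H](CC[C@@H]3CCC=C3Br)[C@]4(C(=O)OC)C[C@H](C15OCCO5)[C@H]2C4=O | intermediate
25 | diol: C20 hydroxymethyl and C14 carbinol (C14 unassigned), C24 dioxolane | C1CN2C[C@@H](CC[C@@H]3CCC=C3Br)[C@]4(CO)C[C@H](C15OCCO5)[C@H]2C4O | intermediate
26 | C20 tert-butyldimethylsilyl ether of 25 | C1CN2C[C@@H](CC[C@@H]3CCC=C3Br)[C@]4(CO[Si](C)(C)C(C)(C)C)C[C@H](C15OCCO5)[C@H]2C4O | intermediate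
27 | C14 ketone (C20 silyl ether, C24 dioxolane) | C1CN2C[C@@H](CC[C@@H]3CCC=C3Br)[C@]4(CO[Si](C)(C)C(C)(C)C)C[C@H](C15OCCO5)[C@H]2C4=O | intermediate
28 | (2-carboxyethyl)triphenylphosphonium bromide | [Br-].OC(=O)CC[P+](c1ccccc1)(c1ccccc1)c1ccccc1 | starting material
29 | C14=C15 alkylidene propanoic acid (C16 cis to C26) | C1CN2C[C@@H](CC[C@@H]3CCC=C3Br)[C@]4(CO[Si](C)(C)C(C)(C)C)C[C@H](C15OCCO5)[C@H]2/C4=C\CC(=O)O | intermediate
30 | methyl ester of 29; alkenyl bromide cyclisation precursor | C1CN2C[C@@H](CC[C@@H]3CCC=C3Br)[C@]4(CO[Si](C)(C)C(C)(C)C)C[C@H](C15OCCO5)[C@H]2/C4=C\CC(=O)OC | intermediate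
31 | pentacyclic C15=C16 E-enoate (ring D closed, C14 quaternary) | C1CN2C[C@H]3CC[C@@H]4CCC=C4[C@]5(/C=C/C(=O)OC)[C@@]3(CO[Si](C)(C)C(C)(C)C)C[C@H](C16OCCO6)[C@H]25 | intermediate
32 | saturated C15–C16 methyl ester | C1CN2C[C@H]3CC[C@@H]4CCC=C4[C@]5(CCC(=O)OC)[C@@]3(CO[Si](C)(C)C(C)(C)C)C[C@H](C16OCCO6)[C@H]25 | intermediate
33 | hydroxy keto ester (C20 OH, C24 ketone, C17 methyl ester) | C1CN2C[C@H]3CC[C@@H]4CCC=C4[C@]5(CCC(=O)OC)[C@@]3(CO)C[C@H](C1=O)[C@H]25 | intermediate
34 | keto lactone lacking the C1 methyl | C1CN2C[C@H]3CC[C@@H]4CCC=C4[C@]45CCC(=O)OC[C@]34C[C@H](C1=O)[C@H]25 | intermediate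
35 | C2-methylene keto lactone | C=C1CN2C[C@H]3CC[C@@H]4CCC=C4[C@]45CCC(=O)OC[C@]34C[C@H](C1=O)[C@H]25 | intermediate
36 | CNP0292775.1 | C[C@@H]1CN2C[C@H]3CC[C@@H]4CCC=C4[C@]45CCC(=O)OC[C@]34C[C@H](C1=O)[C@H]25 | target

**Step count and risks**

Total step count: 24. Longest linear sequence: 24 steps (steps 1 to 24 from cyclopent-2-en-1-one).

Step 20 is the most exposed. Oxidative addition into the hindered alkenyl bromide may be slow, so that base-promoted migration of the C14=C15 bond into conjugation with the ester, or 8-endo insertion, overtakes the 7-exo closure. The fallback sets out from 30: copper-catalysed halide exchange (CuI, NaI, trans-N,N'-dimethylcyclohexane-1,2-diamine, dioxane, 110 °C) gives the alkenyl iodide F1, which is cyclised without phosphine under phase-transfer conditions (Pd(OAc)2, Bu4NCl, KOAc, DMF, 60 °C) through an anionic palladium pathway at lower temperature. It returns to the route at 31.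

Step 18 is next. The carboxylate ylide may collapse by retro-Michael loss of triphenylphosphine before it adds to the crowded C14 ketone. The fallback sets out from 27 and uses the oxido ylide made from (3-hydroxypropyl)triphenylphosphonium bromide and NaN(SiMe3)2, which cannot fragment in that way, to give the homoallylic alcohol F2. Dess–Martin oxidation then gives the β,γ-unsaturated aldehyde F3, and Pinnick oxidation (NaClO2, NaH2PO4, 2-methylbut-2-ene) gives the acid. It returns at 29.

Step 11 is third. Ionisation of the electron-poor α-keto acetal may stall while the carbamate rests as the five-membered hemiaminal on C14. The fallback sets out from 19 and forms the C–C bond before the C–N bond: hydrolysis of the acetal (aqueous HCO2H, 50 °C) gives the keto aldehyde F4; acid-catalysed intramolecular aldol condensation (p-TsOH, benzene, reflux) closes ring C as the enedione F5; piperidine in DMF then removes the carbamate and the freed amine adds to C26 in a 6-exo aza-Michael closure of ring B. It returns at 21.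

Further compounds
F1 | step 20 | alkenyl iodide analogue of 30 | C1CN2C[C@@H](CC[C@@H]3CCC=C3I)[C@]4(CO[Si](C)(C)C(C)(C)C)C[C@H](C15OCCO5)[C@H]2/C4=C\CC(=O)OC
F2 | step 18 | C14=C15 alkylidene propan-1-ol (homoallylic alcohol) | C1CN2C[C@@H](CC[C@@H]3CCC=C3Br)[C@]4(CO[Si](C)(C)C(C)(C)C)C[C@H](C15OCCO5)[C@H]2/C4=C\CCO
F3 | step 18 | C14=C15 alkylidene propanal | C1CN2C[C@@H](CC[C@@H]3CCC=C3Br)[C@]4(CO[Si](C)(C)C(C)(C)C)C[C@H](C15OCCO5)[C@H]2/C4=C\CC=O
F4 | step 11 | N-Fmoc amino keto aldehyde (C26 aldehyde) | COC(=O)[C@@](CCC(C)=O)(C(=O)C=O)[C@@H](CNC(=O)OCC1c2ccccc2-c2ccccc12)CC[C@@H]1CCC=C1Br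
F5 | step 11 | N-Fmoc 3-acetylcyclopent-2-en-1-one (C23=C26 enedione, ring C) | COC(=O)[C@]1(CC(C(C)=O)=CC1=O)[C@@H](CNC(=O)OCC2c3ccccc3-c3ccccc23)CC[C@@H]2CCC=C2Br
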